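**Two extremes.** If ring closure had no competitor, the percentage of ring at one time stands the same at every charge, but at 8.00 min the north-west run, charged with 5.1 mM, reads 38%, more than the 26% of the south run, charged with 21 mM. So take first-order closure against a loss of second order in starting material, and count turnovers. In the dilute extreme, c(ring) is the charge times u, the fraction closed without competition. In the crowded extreme, c(ring) stops following the charge and stands at a ceiling. A real flask lies below both, and to a good approximation the reciprocals add: the reciprocal of c(ring) is the reciprocal of u times the charge plus the reciprocal of the ceiling.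

| flask | starting material | protic impurity | remark | time |
|---|---|---|---|---|
| north-west | 5.1 mM | 6 mM | run made earlier |  |
| south | 21 mM | 6 mM | run made earlier |  |
| green | 8.0 mM | 6.00 mM |  | 12 min |
| grey | 12 mM | 6.00 mM |  | 12 min |
| teal | 20 mM | 6.00 mM |  | 12 min |
| violet | 30 mM | 6.00 mM |  | 12 min |

| run | time / min | ring / % |
|---|---|---|
| north-west | 1.33 | 13 |
| north-west | 2.50 | 18 |
| north-west | 4.00 | 26 |
| north-west | 5.00 | 28 |
| north-west | 6.00 | 31 |
| north-west | 8.00 | 38 |
| south | 0.417 | 2 |
| south | 1.33 | 9 |
| south | 2.50 | 14 |
| south | 4.00 | 19 |
| south | 5.00 | 21 |
| south | 6.00 | 24 |
| south | 8.00 | 26 |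

(standard deviation of a reading: 1.5 percentage points)

- a reading or a percentage of ring counts all its forms, free or not
- the concentration of ring that is asked is that of its free form alone
- "hardly changes" means that all values lie within two and a half points (for a concentration: within two and a half percent of the largest)

- [ring] (only what is free in solution) at the end for green, grey, teal, violet, in this order
- how the row runs (hardly changes / rises all the way / rises, then falls / falls all the way / falls, then rises)

**Reading the ceiling.** Two runs at one time cancel u. At 8.00 min they give 13.1 mM for the ring ceiling, the gap between charges over the gap between reciprocal fractions of ring; the field calls it the effective molarity. The same reckoning gives 13.4 mM at 5.00 min, but 11.2 mM at 4.00 min and 16.9 mM at 6.00 min, so it is a reading with that width.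

**My reckoning.** The north-west run then gives u = 44.6% at 8.00 min, a closure constant of 0.0738 min⁻¹, and u = 58.8% at 12 min. Free and bound ring together then come to 3.46 mM, 4.58 mM, 6.19 mM and 7.51 mM, the last from a charge beyond both runs. The readings count ring in all its forms, so the runs cannot tell free ring from bound ring; free ring stands no higher than these values, and I commit to them as the upper limit of the free row, which I take to rise.

**The forecast.** It assumes “a basic ring that the protic impurity ties up” and subtracts the impurity, where my reckoning does not. It gives 0 mM, 0 mM, 0.3 mM and 1.9 mM: rises all the way.

**The result.** The free row is 3.13 mM, 4.15 mM, 5.71 mM and 7.15 mM: rises all the way.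

    2 starting material → open dimer (k = 5.53 M⁻¹ min⁻¹)
    starting material → ring (k = 0.0869 min⁻¹)
    starting material + ring ⇌ idle adduct, settled at all times (K = 59.0 M⁻¹)
    starting material + ring → side product (k = 1.83 M⁻¹ min⁻¹)
    starting material + protic impurity → quenched substrate (k = 4.45 M⁻¹ min⁻¹)

**The ceiling again.** Green ends with 3.13 mM of free ring and 83.7% of its protic impurity left, against the forecast's 0 mM. Free and bound together, teal holds 6.45 mM at 12.0 min, against 6.19 mM from the ceiling. At 120 min teal has 0% starting material, so u is taken as one, and the ceiling of 13.1 mM gives 7.91 mM; teal holds 8.16 mM.

The numbers in the tables are simulated with constants of no real substance.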